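**Assumption:** the SMILES contains no stereocentre and no stereogenic double bond, so the target is achiral and "single enantiomer" means simply the one compound drawn (5,5'-dichloroatranorin).

**Retrosynthetic overview**
1. Both C–Cl bonds are cut last: a one-pot double electrophilic chlorination of atranorin, in which each ring has exactly one free position.
2. The ring A aldehyde is cut next: Rieche formylation between the two hydroxyls of an orsellinate depside.
3. Key step: the depside is not made by coupling an aryl acid with a phenol. Ring A is instead built on the ester by a Diels–Alder benzannulation of an aryl but-2-ynoate with a 1-methoxy-1,3-bis(silyloxy)diene.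
4. The aryl ynoate comes from commercial atraric acid (ring B, bought intact) and but-2-ynoic acid; the diene comes from commercial methyl 3-(trimethylsilyloxy)but-2-enoate.
5. Ring order: ring B is purchased; ring A is formed in step 3, after the ester link exists. No stereocentres are set.

**Route**

Step 1
Reactants: 1 methyl 3-(trimethylsilyloxy)but-2-enoate (E/Z mixture as supplied)
Product: 3 1-methoxy-1,3-bis(trimethylsilyloxy)buta-1,3-diene (Chan's diene), via lithium dienolate 2 (not isolated)
Conditions: LiN(iPr)2 (1.1 equiv), THF, −78 °C, 1 h; Me3SiCl (1.2 equiv), −78 to 23 °C; hexane, filter, distil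
Reagents that add atoms: chlorotrimethylsilane, C[Si](C)(C)Cl
Why: Kinetic γ-deprotonation of the β-silyloxy enoate by lithium diisopropylamide gives the extended ester dienolate 2, which is O-silylated (silyl ketene acetal formation); no stereocentre is made and the enol-ether geometry is irrelevant because those carbons become aromatic.

Step 2
Reactants: 4 methyl 2,4-dihydroxy-3,6-dimethylbenzoate (atraric acid); 5 but-2-ynoic acid
Product: 7 methyl 4-(but-2-ynoyloxy)-2-hydroxy-3,6-dimethylbenzoate, via O-acylisourea 6 (not isolated)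
Conditions: N,N'-dicyclohexylcarbodiimide (1.2 equiv), 4-(dimethylamino)pyridine (5 mol %), CH2Cl2, 0 to 23 °C
Reagents that add atoms: none
Why: Steglich esterification; the 2-OH is hydrogen-bonded to the neighbouring methyl ester and flanked on both sides, so only the free 4-OH attacks the carbodiimide-activated acid 6; no stereocentre.

Step 3
Reactants: 7 methyl 4-(but-2-ynoyloxy)-2-hydroxy-3,6-dimethylbenzoate; 3 1-methoxy-1,3-bis(trimethylsilyloxy)buta-1,3-diene
Product: 9 methyl 4-[(2,4-dihydroxy-6-methylbenzoyl)oxy]-2-hydroxy-3,6-dimethylbenzoate, via Diels–Alder cycloadduct 8 (not isolated)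
Conditions: 3 (3 equiv), toluene, 115 °C, sealed tube, 36 h; then 1 M HCl (aq), THF, 23 °C
Reagents that add atoms: none
Why: Diels–Alder benzannulation of a 2-alkynoate with a 1-alkoxy-1,3-bis(silyloxy)diene (known reaction type, here on an aryl ester): the nucleophilic CH2 terminus of the diene bonds to the methyl-bearing β-carbon of the ynoate and the ketene-acetal carbon to the α-carbon, and acid then collapses the mixed ketal of 8 (loss of methanol and both silyl groups) to the 2,4-dihydroxy-6-methylbenzoate, so ring A is formed with the depside ester already in place; the sp3 ketal carbon of 8 is racemic and vanishes on aromatization, and any silylation of the ring B hydroxyl by excess diene is reversed in the same work-up.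

Step 4
Reactants: 9 methyl 4-[(2,4-dihydroxy-6-methylbenzoyl)oxy]-2-hydroxy-3,6-dimethylbenzoate
Product: 11 methyl 4-[(3-formyl-2,4-dihydroxy-6-methylbenzoyl)oxy]-2-hydroxy-3,6-dimethylbenzoate (atranorin), via chloro(methoxy)methyl arene 10 (not isolated)
Conditions: Cl2CHOMe (1.5 equiv), TiCl4 (4 equiv), CH2Cl2, −20 to 0 °C; then 1 M HCl (aq), 23 °C
Reagents that add atoms: dichloromethyl methyl ether, COC(Cl)Cl; water, O
Why: Rieche formylation; TiCl4 binds the phenols and directs the chloro(methoxy)methyl cation to C3 of ring A, the carbon ortho to both hydroxyls (ring B has no free position ortho to a hydroxyl and is less activated), and aqueous hydrolysis of 10 releases the aldehyde; the transient CHCl(OMe) centre is racemic and is destroyed.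

Step 5
Reactants: 11 atranorin
Product: 13 methyl 5-chloro-4-[(3-chloro-5-formyl-4,6-dihydroxy-2-methylbenzoyl)oxy]-2-hydroxy-3,6-dimethylbenzoate (target), via chloroatranorin 12 (not isolated)
Conditions: SO2Cl2 (2.3 equiv), CH2Cl2/Et2O, 0 to 23 °C, dark
Reagents that add atoms: sulfuryl chloride, O=S(=O)(Cl)Cl
Why: Twofold electrophilic aromatic chlorination; after formylation each ring has one unsubstituted carbon, activated by hydroxyl (C5 of ring A ortho to 4-OH and para to 2-OH; C5 of ring B para to its 2-OH), so only the 5,5'-dichloride can form, with ring A reacting first via 12; no stereocentre.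

**Compound list**
1 | methyl 3-(trimethylsilyloxy)but-2-enoate (E/Z mixture, geometry inconsequential) | COC(=O)C=C(C)O[Si](C)(C)C | starting material
2 | lithium 1-methoxy-3-(trimethylsilyloxy)buta-1,3-dien-1-olate (not isolated; geometry inconsequential) | [Li+].[O-]C(OC)=CC(=C)O[Si](C)(C)C | intermediate
3 | 1-methoxy-1,3-bis(trimethylsilyloxy)buta-1,3-diene (Chan's diene; geometry at C1=C2 inconsequential) | COC(O[Si](C)(C)C)=CC(=C)O[Si](C)(C)C | intermediate
4 | methyl 2,4-dihydroxy-3,6-dimethylbenzoate (atraric acid) | COC(=O)c1c(C)cc(O)c(C)c1O | starting material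
5 | but-2-ynoic acid | CC#CC(=O)O | starting material
6 | O-(but-2-ynoyl)-N,N'-dicyclohexylisourea (not isolated) | CC#CC(=O)OC(=NC1CCCCC1)NC1CCCCC1 | intermediate
7 | methyl 4-(but-2-ynoyloxy)-2-hydroxy-3,6-dimethylbenzoate | COC(=O)c1c(C)cc(OC(=O)C#CC)c(C)c1O | intermediate
8 | methyl 2-hydroxy-4-{[6-methoxy-2-methyl-4,6-bis(trimethylsilyloxy)cyclohexa-1,4-diene-1-carbonyl]oxy}-3,6-dimethylbenzoate (not isolated; racemic at the ketal carbon) | COC(=O)c1c(C)cc(OC(=O)C2=C(C)CC(O[Si](C)(C)C)=CC2(OC)O[Si](C)(C)C)c(C)c1O | intermediate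
9 | methyl 4-[(2,4-dihydroxy-6-methylbenzoyl)oxy]-2-hydroxy-3,6-dimethylbenzoate | COC(=O)c1c(C)cc(OC(=O)c2c(C)cc(O)cc2O)c(C)c1O | intermediate
10 | methyl 4-({3-[chloro(methoxy)methyl]-2,4-dihydroxy-6-methylbenzoyl}oxy)-2-hydroxy-3,6-dimethylbenzoate (not isolated; racemic) | COC(=O)c1c(C)cc(OC(=O)c2c(C)cc(O)c(C(Cl)OC)c2O)c(C)c1O | intermediate
11 | atranorin, methyl 4-[(3-formyl-2,4-dihydroxy-6-methylbenzoyl)oxy]-2-hydroxy-3,6-dimethylbenzoate | COC(=O)c1c(C)cc(OC(=O)c2c(C)cc(O)c(C=O)c2O)c(C)c1O | intermediate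
12 | chloroatranorin, methyl 4-[(3-chloro-5-formyl-4,6-dihydroxy-2-methylbenzoyl)oxy]-2-hydroxy-3,6-dimethylbenzoate (not isolated) | COC(=O)c1c(C)cc(OC(=O)c2c(C)c(Cl)c(O)c(C=O)c2O)c(C)c1O | intermediate
13 | methyl 5-chloro-4-[(3-chloro-5-formyl-4,6-dihydroxy-2-methylbenzoyl)oxy]-2-hydroxy-3,6-dimethylbenzoate (achiral) | COC(=O)c1c(C)c(Cl)c(OC(=O)c2c(C)c(Cl)c(O)c(C=O)c2O)c(C)c1O | target

**Totals**
Total step count: 5. Longest linear sequence: 4 steps (4 → 7 → 9 → 11 → 13; the diene branch 1 → 3 joins at step 3 and is equally long).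

**Three steps most likely to fail, with fallbacks**

Risk 1, step 3 (Diels–Alder benzannulation). But-2-ynoates are sluggish dienophiles, the diene is thermally fragile, and loss of silanol instead of methanol would give a 2-O-methyl ether. The fallback sets out from 4 and comes back at 9, and replaces the benzannulation by a classical depside coupling. Commercial methyl 2,4-dihydroxy-6-methylbenzoate is benzylated (benzyl bromide, K2CO3, acetone, reflux) to methyl 2,4-bis(benzyloxy)-6-methylbenzoate F1. Saponification (KOH, aqueous DMSO, 80 °C; then HCl) gives 2,4-bis(benzyloxy)-6-methylbenzoic acid F2. Trifluoroacetic anhydride in toluene at 23 °C converts F2 into 2,4-bis(benzyloxy)-6-methylbenzoic trifluoroacetic anhydride F3, which acylates the 4-OH of 4 to give methyl 4-{[2,4-bis(benzyloxy)-6-methylbenzoyl]oxy}-2-hydroxy-3,6-dimethylbenzoate F4. Hydrogenolysis (H2, Pd/C, ethyl acetate) removes both benzyl groups and delivers 9.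

Risk 2, step 4 (formylation regiochemistry). Attack at C5 of ring A instead of C3 would give the isomeric aldehyde. The fallback sets out from 9 and comes back at 12; it uses the chlorine the target needs anyway as a blocking group. One equivalent of SO2Cl2 (Et2O, 0 °C) chlorinates the most activated site, C5 of ring A (para to the chelated 2-OH), giving methyl 4-[(3-chloro-4,6-dihydroxy-2-methylbenzoyl)oxy]-2-hydroxy-3,6-dimethylbenzoate F5. Rieche formylation (Cl2CHOMe, TiCl4, CH2Cl2) can then only reach C3 and proceeds through methyl 4-({3-chloro-5-[chloro(methoxy)methyl]-4,6-dihydroxy-2-methylbenzoyl}oxy)-2-hydroxy-3,6-dimethylbenzoate F6, whose hydrolysis gives 12. Here 12 is isolated and taken through step 5 with 1.1 equiv of SO2Cl2.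

Risk 3, step 5 (double chlorination). Ring B, a salicylate-type ring, may chlorinate too slowly, leaving 12 or inviting side-chain chlorination under forcing conditions. The fallback sets out from 4 and comes back at 13; it installs the ring B chlorine first, where it is trivial.
- SO2Cl2 (1.05 equiv, Et2O, 0 °C) converts 4 into methyl 5-chloro-2,4-dihydroxy-3,6-dimethylbenzoate F7.
- Steglich esterification with 5 (through 6) gives methyl 4-(but-2-ynoyloxy)-5-chloro-2-hydroxy-3,6-dimethylbenzoate F8.
- Cycloaddition with 3 gives methyl 5-chloro-2-hydroxy-4-{[6-methoxy-2-methyl-4,6-bis(trimethylsilyloxy)cyclohexa-1,4-diene-1-carbonyl]oxy}-3,6-dimethylbenzoate F9, which aromatizes on acid work-up to methyl 5-chloro-4-[(2,4-dihydroxy-6-methylbenzoyl)oxy]-2-hydroxy-3,6-dimethylbenzoate F10.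
- Rieche formylation passes through methyl 5-chloro-4-({3-[chloro(methoxy)methyl]-2,4-dihydroxy-6-methylbenzoyl}oxy)-2-hydroxy-3,6-dimethylbenzoate F11 to methyl 5-chloro-4-[(3-formyl-2,4-dihydroxy-6-methylbenzoyl)oxy]-2-hydroxy-3,6-dimethylbenzoate F12.
- A single, fast ring A chlorination (SO2Cl2, 1.1 equiv) then gives 13.

**Further compounds**
F1 | step 3 | methyl 2,4-bis(benzyloxy)-6-methylbenzoate | COC(=O)c1c(C)cc(OCc2ccccc2)cc1OCc1ccccc1
F2 | step 3 | 2,4-bis(benzyloxy)-6-methylbenzoic acid | OC(=O)c1c(C)cc(OCc2ccccc2)cc1OCc1ccccc1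
F3 | step 3 | 2,4-bis(benzyloxy)-6-methylbenzoic trifluoroacetic anhydride | O=C(OC(=O)C(F)(F)F)c1c(C)cc(OCc2ccccc2)cc1OCc1ccccc1
F4 | step 3 | methyl 4-{[2,4-bis(benzyloxy)-6-methylbenzoyl]oxy}-2-hydroxy-3,6-dimethylbenzoate | COC(=O)c1c(C)cc(OC(=O)c2c(C)cc(OCc3ccccc3)cc2OCc2ccccc2)c(C)c1O
F5 | step 4 | methyl 4-[(3-chloro-4,6-dihydroxy-2-methylbenzoyl)oxy]-2-hydroxy-3,6-dimethylbenzoate | COC(=O)c1c(C)cc(OC(=O)c2c(C)c(Cl)c(O)cc2O)c(C)c1O
F6 | step 4 | methyl 4-({3-chloro-5-[chloro(methoxy)methyl]-4,6-dihydroxy-2-methylbenzoyl}oxy)-2-hydroxy-3,6-dimethylbenzoate | COC(=O)c1c(C)cc(OC(=O)c2c(C)c(Cl)c(O)c(C(Cl)OC)c2O)c(C)c1O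
F7 | step 5 | methyl 5-chloro-2,4-dihydroxy-3,6-dimethylbenzoate | COC(=O)c1c(C)c(Cl)c(O)c(C)c1O
F8 | step 5 | methyl 4-(but-2-ynoyloxy)-5-chloro-2-hydroxy-3,6-dimethylbenzoate | COC(=O)c1c(C)c(Cl)c(OC(=O)C#CC)c(C)c1O
F9 | step 5 | methyl 5-chloro-2-hydroxy-4-{[6-methoxy-2-methyl-4,6-bis(trimethylsilyloxy)cyclohexa-1,4-diene-1-carbonyl]oxy}-3,6-dimethylbenzoate | COC(=O)c1c(C)c(Cl)c(OC(=O)C2=C(C)CC(O[Si](C)(C)C)=CC2(OC)O[Si](C)(C)C)c(C)c1O
F10 | step 5 | methyl 5-chloro-4-[(2,4-dihydroxy-6-methylbenzoyl)oxy]-2-hydroxy-3,6-dimethylbenzoate | COC(=O)c1c(C)c(Cl)c(OC(=O)c2c(C)cc(O)cc2O)c(C)c1O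
F11 | step 5 | methyl 5-chloro-4-({3-[chloro(methoxy)methyl]-2,4-dihydroxy-6-methylbenzoyl}oxy)-2-hydroxy-3,6-dimethylbenzoate | COC(=O)c1c(C)c(Cl)c(OC(=O)c2c(C)cc(O)c(C(Cl)OC)c2O)c(C)c1O
F12 | step 5 | methyl 5-chloro-4-[(3-formyl-2,4-dihydroxy-6-methylbenzoyl)oxy]-2-hydroxy-3,6-dimethylbenzoate | COC(=O)c1c(C)c(Cl)c(OC(=O)c2c(C)cc(O)c(C=O)c2O)c(C)c1O
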